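The plan rests on removing the inner catechol oxygen of ring A and of ring C retrosynthetically, which turns the target into a resorcinol-type macrocyclic bis(bibenzyl) dimethyl ether. In the forward sense one double ortho-lithiation, borylation and oxidation forms both C–O bonds: on ring A and on ring C the only C–H that lies between the methoxy carbon and the diaryl-ether carbon is flanked by two oxygens and is metalated preferentially. The precursor is the 17-membered tetra-aryl macrocycle carrying one methoxy group on ring A and one on ring C, assembled by two ether formations, a Heck coupling and a McMurry ring closure.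

Key step: step 7

Remark: ring A is the 1,3,5-trisubstituted ring that comes from 1, ring B the para-phenylene ring, ring C the ring that comes from 4, ring D the ortho-phenylene ring that comes from 5. The two CH2CH2 bridges are made by two different reactions (Heck, then McMurry), so two like formyl groups never have to be told apart.

Step 1
Reactants: 1 3-hydroxy-5-methoxybenzaldehyde; 2 4-vinylphenylboronic acid
Product: 3 3-methoxy-5-(4-vinylphenoxy)benzaldehyde
Conditions: Cu(OAc)2 (1 equiv, reoxidised by air), pyridine, 4 Å MS, CH2Cl2, open to dry air, rt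
Reagents that add atoms: none
Why: Chan–Lam oxidative coupling joins the phenoxide of 1 and the aryl group of 2 on copper and releases the diaryl ether at room temperature, where the formyl and vinyl groups are inert; air returns copper to the divalent state.

Step 2
Reactants: 4 2-bromo-5-methoxyphenol; 5 2-fluorobenzaldehyde
Product: 6 2-(2-bromo-5-methoxyphenoxy)benzaldehyde
Conditions: K2CO3, DMF, 110 °C
Reagents that add atoms: none
Why: Nucleophilic aromatic substitution (SNAr): the ortho-formyl group stabilises the Meisenheimer adduct so the phenoxide of 4 displaces fluoride, while the unactivated C–Br bond is untouched.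

Step 3
Reactants: 3 3-methoxy-5-(4-vinylphenoxy)benzaldehyde; 6 2-(2-bromo-5-methoxyphenoxy)benzaldehyde
Product: 7 3-[4-[(E)-2-[2-(2-formylphenoxy)-4-methoxyphenyl]ethenyl]phenoxy]-5-methoxybenzaldehyde
Conditions: Pd2(dba)3 (cat.), [(t-Bu)3PH]BF4 (cat.), Cy2NMe, 1,4-dioxane, 80 °C
Reagents that add atoms: none
Why: Mizoroki–Heck reaction: zerovalent palladium inserts into the C–Br bond of 6, the aryl group adds to the terminal vinyl carbon of 3 and syn β-hydride elimination gives the (E)-stilbene; aldehydes are tolerated and the bulky electron-rich phosphine lets the electron-rich ortho-substituted bromide react at moderate temperature.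

Step 4
Reactants: 7 (E)-stilbene dialdehyde
Product: 8 3-[4-[2-[2-(2-formylphenoxy)-4-methoxyphenyl]ethyl]phenoxy]-5-methoxybenzaldehyde
Conditions: H2 (1 atm), Pd/C, Ph2S (cat.), EtOAc, rt
Reagents that add atoms: none
Why: Heterogeneous catalytic hydrogenation on a sulfide-moderated palladium surface should still reduce the stilbene C=C bond but not the two aromatic aldehydes or the aryl ethers.

Step 5
Reactants: 8 bibenzyl dialdehyde
Product: 9 macrocyclic stilbene (ring A–CH=CH–ring D; mixture of Z and E isomers)
Conditions: TiCl4, Zn, pyridine, THF, reflux; 8 added slowly by syringe pump (high dilution)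
Reagents that add atoms: none
Why: Intramolecular McMurry coupling: low-valent titanium couples the two formyl groups to a titanium pinacolate that is deoxygenated at reflux to the alkene, and slow addition keeps 8 dilute so ring closure outruns oligomerisation; either alkene geometry is acceptable because the bond is saturated next.

Step 6
Reactants: 9 macrocyclic stilbene
Product: 10 macrocyclic bis(bibenzyl) dimethyl ether (one OMe on ring A, one OMe on ring C)
Conditions: H2 (1 atm), Pd/C, EtOAc–EtOH, rt
Reagents that add atoms: none
Why: Catalytic hydrogenation of the disubstituted stilbene double bond; aryl ethers are stable and both geometric isomers converge on the same bibenzyl.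

Step 7
Reactants: 10 macrocyclic bis(bibenzyl) dimethyl ether
Product: 13 macrocycle with an inner OH next to OMe on ring A and on ring C, via dilithiated macrocycle 11 (not isolated), via bis(dimethoxyboryl) macrocycle 12 (not isolated)
Conditions: n-BuLi (4 equiv), TMEDA, THF, −40 → 0 °C; B(OMe)3 (excess), −78 °C → rt; then 30% aq H2O2, aq NaOH, 0 °C → rt
Reagents that add atoms: hydrogen peroxide, OO (the two new phenolic oxygens); trimethyl borate, COB(OC)OC (boron and methoxy groups of intermediate 12 only); n-butyllithium, [Li]CCCC (lithium of intermediate 11 only)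
Why: The n-BuLi–TMEDA complex is pre-coordinated by the methoxy and aryloxy oxygens and removes the proton between them on ring A (the C–H between the OMe carbon and the carbon bearing the oxygen to ring B) and on ring C (the C–H between the OMe carbon and the carbon bearing the oxygen to ring D) to give 11; each C–Li bond then attacks B(OMe)3 to give 12, and hydroperoxide adds to boron and triggers a 1,2-aryl shift from boron to oxygen, so hydrolysis leaves the phenols. The closest known reaction type is directed ortho-metalation of 1,3-dialkoxy- and alkoxy-aryloxy-benzenes at the carbon flanked by both oxygens, followed by borylation and oxidation. No ring is closed and no stereocentre is formed; the two new bonds are aryl C–O bonds. The step needs site selectivity over the singly activated ortho positions of rings B and D, the remaining positions of rings A and C and the four benzylic CH2 groups. It is secured because only one C–H per ring has two ortho oxygens, which makes it both the most acidic and the best chelated, and because the cold lithiation disfavours lateral deprotonation. Both sites lie outside the macrocyclic path and are sterically accessible.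

Step 8
Reactants: 13 bis-phenol dimethyl ether macrocycle
Product: 14 target bis-catechol macrocycle (CNP0114693.0)
Conditions: BBr3 (excess), CH2Cl2, −78 °C → rt; then ice-water, work-up under argon
Reagents that add atoms: none
Why: Lewis acid-mediated aryl methyl ether cleavage: BBr3 coordinates each methoxy oxygen and bromide attacks the methyl carbon (SN2), whereas the diaryl ether bonds offer no alkyl carbon and survive; hydrolysis frees the two catechols.

Compound list
1 | 3-hydroxy-5-methoxybenzaldehyde | COc1cc(O)cc(C=O)c1 | starting material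
2 | 4-vinylphenylboronic acid | OB(O)c1ccc(C=C)cc1 | starting material
3 | 3-methoxy-5-(4-vinylphenoxy)benzaldehyde | COc1cc(C=O)cc(Oc2ccc(C=C)cc2)c1 | intermediate
4 | 2-bromo-5-methoxyphenol | COc1ccc(Br)c(O)c1 | starting material
5 | 2-fluorobenzaldehyde | O=Cc1ccccc1F | starting material
6 | 2-(2-bromo-5-methoxyphenoxy)benzaldehyde | COc1ccc(Br)c(Oc2ccccc2C=O)c1 | intermediate
7 | 3-[4-[(E)-2-[2-(2-formylphenoxy)-4-methoxyphenyl]ethenyl]phenoxy]-5-methoxybenzaldehyde | COc1cc(C=O)cc(Oc2ccc(/C=C/c3ccc(OC)cc3Oc3ccccc3C=O)cc2)c1 | intermediate
8 | 3-[4-[2-[2-(2-formylphenoxy)-4-methoxyphenyl]ethyl]phenoxy]-5-methoxybenzaldehyde | COc1cc(C=O)cc(Oc2ccc(CCc3ccc(OC)cc3Oc3ccccc3C=O)cc2)c1 | intermediate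
9 | macrocyclic stilbene, 17-membered ring, CH=CH between ring A and ring D, Z/E mixture (geometry left open) | COc1cc2cc(c1)Oc1ccc(cc1)CCc1ccc(OC)cc1Oc1ccccc1C=C2 | intermediate
10 | macrocyclic bis(bibenzyl) dimethyl ether (ring A: OMe, O to ring B, CH2CH2 to ring D in a 1,3,5 pattern; ring C: CH2CH2 to ring B, ortho O to ring D, para OMe) | COc1cc2cc(c1)Oc1ccc(cc1)CCc1ccc(OC)cc1Oc1ccccc1CC2 | intermediate
11 | dilithiated macrocycle (Li between OMe and OAr on ring A and on ring C) | COc1cc2cc(c1[Li])Oc1ccc(cc1)CCc1ccc(OC)c([Li])c1Oc1ccccc1CC2 | intermediate (not isolated)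
12 | bis(dimethoxyboryl) macrocycle (B(OMe)2 at the same two carbons) | COc1cc2cc(c1B(OC)OC)Oc1ccc(cc1)CCc1ccc(OC)c(B(OC)OC)c1Oc1ccccc1CC2 | intermediate (not isolated)
13 | macrocycle with inner OH and outer OMe on ring A and on ring C | COc1cc2cc(c1O)Oc1ccc(cc1)CCc1ccc(OC)c(O)c1Oc1ccccc1CC2 | intermediate
14 | target bis-catechol macrocycle CNP0114693.0 (achiral) | Oc1cc2cc(c1O)Oc1ccc(cc1)CCc1ccc(O)c(O)c1Oc1ccccc1CC2 | target

Total step count: 8. Longest linear sequence: 7 steps (step 1 or step 2, then steps 3 to 8).

Steps most likely to fail

Step 7 (key step). What may go wrong is metalation at a wrong site (lateral deprotonation of a bibenzyl CH2, or ortho-lithiation on ring B or ring D) or metalation of only one of the two rings, which would give mono- and mis-hydroxylated macrocycles. The fallback carries the inner oxygens through from the start, setting out from 2 and 5 and returning at 14.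
- Commercial 2,3-dimethoxyphenol (COc1cccc(O)c1OC) is brominated at its only free ortho position (NBS, cat. i-Pr2NH, CH2Cl2, 0 °C, amine-directed ortho-bromination) to give 6-bromo-2,3-dimethoxyphenol F1.
- Chan–Lam coupling of commercial 3-hydroxy-4,5-dimethoxybenzaldehyde (COc1cc(C=O)cc(O)c1OC) with 2 gives 3,4-dimethoxy-5-(4-vinylphenoxy)benzaldehyde F2.
- SNAr of F1 on 5 gives 2-(6-bromo-2,3-dimethoxyphenoxy)benzaldehyde F3.
- Heck coupling of F2 with F3 gives the tetramethoxy (E)-stilbene dialdehyde F4.
- Sulfide-moderated hydrogenation gives the tetramethoxy bibenzyl dialdehyde F5.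
- McMurry closure at high dilution gives the tetramethoxy macrocyclic stilbene F6.
- Hydrogenation gives the tetramethyl ether macrocycle F7.
- BBr3 cleaves all four methyl ethers and the route is rejoined at 14.

Step 5. What may go wrong is intermolecular carbonyl coupling to dimers and oligomers, or arrest at the titanium pinacolate, in a closure that must fold the ortho-linked rings C and D back towards ring A. The fallback closes the same C=C bond by ring-closing metathesis, setting out from 8. Double Wittig methylenation (Ph3P=CH2 from MePPh3Br and KOt-Bu, THF) gives 1-ethenyl-3-[4-[2-[2-(2-ethenylphenoxy)-4-methoxyphenyl]ethyl]phenoxy]-5-methoxybenzene F8. With second-generation Grubbs catalyst, RuCl2(=CHPh)(PCy3)(H2IMes), in dilute toluene at 80 °C this should lose ethene and give macrocyclic stilbene 9, where the route is rejoined.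

Step 1. What may go wrong is slow aryl transfer from boron to copper with the weakly nucleophilic formyl-phenol, so that protodeboronation, oxidative hydroxylation of the boronic acid or polymerisation through the vinyl group consume 2. The fallback forms the same ether by SNAr and makes the vinyl group afterwards, setting out from 1 and returning at 3.
- Ethylene glycol and TsOH in toluene with azeotropic removal of water give 3-(1,3-dioxolan-2-yl)-5-methoxyphenol F9.
- Its potassium phenoxide displaces fluoride from commercial 4-fluorobenzaldehyde (O=Cc1ccc(F)cc1; K2CO3, DMF, 120 °C) to give 4-[3-(1,3-dioxolan-2-yl)-5-methoxyphenoxy]benzaldehyde F10.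
- Wittig methylenation (Ph3P=CH2, THF) gives 2-[3-methoxy-5-(4-vinylphenoxy)phenyl]-1,3-dioxolane F11.
- Dilute HCl in THF removes the acetal and the route is rejoined at 3.

Further compounds
F1 | step 7 | 6-bromo-2,3-dimethoxyphenol | COc1ccc(Br)c(O)c1OC
F2 | step 7 | 3,4-dimethoxy-5-(4-vinylphenoxy)benzaldehyde | COc1cc(C=O)cc(Oc2ccc(C=C)cc2)c1OC
F3 | step 7 | 2-(6-bromo-2,3-dimethoxyphenoxy)benzaldehyde | COc1ccc(Br)c(Oc2ccccc2C=O)c1OC
F4 | step 7 | 3-[4-[(E)-2-[2-(2-formylphenoxy)-3,4-dimethoxyphenyl]ethenyl]phenoxy]-4,5-dimethoxybenzaldehyde | COc1cc(C=O)cc(Oc2ccc(/C=C/c3ccc(OC)c(OC)c3Oc3ccccc3C=O)cc2)c1OC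
F5 | step 7 | 3-[4-[2-[2-(2-formylphenoxy)-3,4-dimethoxyphenyl]ethyl]phenoxy]-4,5-dimethoxybenzaldehyde | COc1cc(C=O)cc(Oc2ccc(CCc3ccc(OC)c(OC)c3Oc3ccccc3C=O)cc2)c1OC
F6 | step 7 | tetramethoxy macrocyclic stilbene (CH=CH between ring A and ring D, geometry left open) | COc1cc2cc(c1OC)Oc1ccc(cc1)CCc1ccc(OC)c(OC)c1Oc1ccccc1C=C2
F7 | step 7 | tetramethyl ether of the target macrocycle | COc1cc2cc(c1OC)Oc1ccc(cc1)CCc1ccc(OC)c(OC)c1Oc1ccccc1CC2
F8 | step 5 | 1-ethenyl-3-[4-[2-[2-(2-ethenylphenoxy)-4-methoxyphenyl]ethyl]phenoxy]-5-methoxybenzene | COc1cc(C=C)cc(Oc2ccc(CCc3ccc(OC)cc3Oc3ccccc3C=C)cc2)c1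
F9 | step 1 | 3-(1,3-dioxolan-2-yl)-5-methoxyphenol | COc1cc(O)cc(c1)C1OCCO1
F10 | step 1 | 4-[3-(1,3-dioxolan-2-yl)-5-methoxyphenoxy]benzaldehyde | COc1cc(Oc2ccc(C=O)cc2)cc(c1)C1OCCO1
F11 | step 1 | 2-[3-methoxy-5-(4-vinylphenoxy)phenyl]-1,3-dioxolane | COc1cc(Oc2ccc(C=C)cc2)cc(c1)C1OCCO1
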